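**Retrosynthetic overview**

- Ring numbering: C1 (CO2H), C2 (=CH), C3 (O-6-methylheptanoyl), C4 (O-tigloyl), C5 (OAc), C6 (CH2). The acid is unmasked last from a tert-butyl ester, and the acyl groups go on one at a time after ring formation (O5, then allylic O3, then O4).
- The only ring, the cyclohexene, is closed at C5–C6 with SmI2. C5 is an aldehyde and C6 is the CH2 terminus of an acrylate whose neighbouring C2 carries an acetate; loss of that acetate places C1=C2.
- The plan rests on the trans C3–O/C4–O pair flanked by C2 and C5. These four carbons are the C2-symmetric D-threitol (D-tartrate) chain, so C3 and C4 are bought. Only C5 is created, in the ring closure, under control of the trans-fused O3/O4 dioxolane.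
- C1, C6 and the ester carbon come from tert-butyl acrylate by a Morita–Baylis–Hillman reaction at C2.

Key step: step 8

Remark 1: compounds 6 to 9 are carried as mixtures of epimers at the carbinol/acetoxy carbon (ring C2), because this centre becomes sp2 in step 8.
Remark 2: the ring numbering above is also used for the open-chain intermediates. Diol 2 can be bought, which would remove step 1.

**Route**

Step 1
Reactants: 1 dimethyl 2,3-O-isopropylidene-D-tartrate [dimethyl (4S,5S)-2,2-dimethyl-1,3-dioxolane-4,5-dicarboxylate]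
Product: 2 2,3-O-isopropylidene-D-threitol [(4R,5R)-2,2-dimethyl-1,3-dioxolane-4,5-diyl]dimethanol
Conditions: LiAlH4, THF, 0 °C → reflux; Fieser work-up
Reagents that add atoms: none
Why: LiAlH4 reduction of both esters to primary alcohols does not touch the ketal or the C–O bonds at the two stereocentres.

Step 2
Reactants: 2 2,3-O-isopropylidene-D-threitol
Product: 3 [(4R,5R)-5-({[tert-butyl(dimethyl)silyl]oxy}methyl)-2,2-dimethyl-1,3-dioxolan-4-yl]methanol
Conditions: NaH (1.0 equiv), THF, 0 °C → rt; then TBSCl (1.0 equiv)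
Reagents that add atoms: tert-butyldimethylsilyl chloride, CC(C)(C)[Si](C)(C)Cl
Why: Monosilylation of a symmetrical diol through its sparingly soluble monosodium alkoxide (silyl ether formation) should stop after one silyl group, and the C2 symmetry makes the two hydroxyls equivalent.

Step 3
Reactants: 3 mono-TBS ether of the threitol acetonide
Product: 4 (4S,5R)-5-({[tert-butyl(dimethyl)silyl]oxy}methyl)-2,2-dimethyl-1,3-dioxolane-4-carbaldehyde
Conditions: Dess–Martin periodinane, NaHCO3, CH2Cl2, 0 °C → rt
Reagents that add atoms: none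
Why: Buffered Dess–Martin oxidation of the primary alcohol gives the α-alkoxy aldehyde without base, and the trans-disubstituted dioxolane is in any case the stable arrangement.

Step 4
Reactants: 4 silyloxy aldehyde; 5 tert-butyl acrylate
Product: 6 tert-butyl 2-[(RS)-hydroxy{(4R,5R)-5-({[tert-butyl(dimethyl)silyl]oxy}methyl)-2,2-dimethyl-1,3-dioxolan-4-yl}methyl]prop-2-enoate
Conditions: quinuclidine (0.5 equiv), MeOH (0.75 equiv), neat in 5 (3 equiv), rt
Reagents that add atoms: none
Why: Morita–Baylis–Hillman reaction: the amine–acrylate zwitterion adds to the activated α-alkoxy aldehyde and methanol assists the proton transfer; the new carbinol centre (ring C2) is left uncontrolled because step 8 erases it.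

Step 5
Reactants: 6 Morita–Baylis–Hillman alcohol
Product: 7 tert-butyl 2-[(RS)-acetoxy{(4R,5R)-5-({[tert-butyl(dimethyl)silyl]oxy}methyl)-2,2-dimethyl-1,3-dioxolan-4-yl}methyl]prop-2-enoate
Conditions: Ac2O, pyridine, DMAP (cat.), CH2Cl2, 0 °C
Reagents that add atoms: acetic anhydride, CC(=O)OC(C)=O
Why: DMAP-catalysed acetylation of the secondary allylic alcohol at 0 °C installs the leaving group for step 8 without allylic transposition.

Step 6
Reactants: 7 silyl ether acetate
Product: 8 tert-butyl 2-[(RS)-acetoxy{(4R,5R)-5-(hydroxymethyl)-2,2-dimethyl-1,3-dioxolan-4-yl}methyl]prop-2-enoate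
Conditions: HF·pyridine, pyridine, THF, 0 °C → rt
Reagents that add atoms: none
Why: Buffered HF·pyridine desilylation cleaves the primary TBS ether in a non-basic medium, which avoids acetyl migration and attack on the allylic acetate and is tolerated by the ketal.

Step 7
Reactants: 8 primary alcohol
Product: 9 tert-butyl 2-[(RS)-acetoxy{(4R,5S)-5-formyl-2,2-dimethyl-1,3-dioxolan-4-yl}methyl]prop-2-enoate
Conditions: Dess–Martin periodinane, NaHCO3, CH2Cl2, 0 °C → rt; used crude at once
Reagents that add atoms: none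
Why: Dess–Martin oxidation gives the aldehyde under neutral conditions that leave the allylic acetate, the acrylate and the ketal intact.

Step 8
Reactants: 9 aldehyde Morita–Baylis–Hillman acetate
Product: 11 tert-butyl (3R,4R,5S)-5-hydroxy-3,4-(isopropylidenedioxy)cyclohex-1-ene-1-carboxylate, via bis-samarium β-acetoxy enolate 10 (not isolated)
Conditions: SmI2 (2.2 equiv, 0.1 M in THF) added slowly to 9 (0.005 M) and HMPA (9 equiv) in THF, −78 °C → −40 °C; sat. aq. NH4Cl
Reagents that add atoms: none
Why: Proposed new method: electron transfer from SmI2 to the C5 aldehyde gives a ketyl that attacks the unsubstituted acrylate carbon C6, a second electron converts the ester-stabilised C1 radical into the trivalent samarium enolate 10, and E1cB loss of the C2 acetate from 10 leaves the C1=C2 enoate; should the acrylate be reduced first, acetate loss gives a 2-(alkoxycarbonyl)allylsamarium that can reach the aldehyde only through C6 (attack through C2 would make a cyclobutane), so both orders of events lead to 11. The closest known reaction types are SmI2 ketyl–acrylate reductive cyclisations of sugar-derived alkoxy aldehydes and the SmI2 reductive removal of acetate from Morita–Baylis–Hillman acetates, which have not been merged into one ring closure with radical-polar crossover. The cyclohexene is closed in the 6-endo-trig mode, preferred over 5-exo because the nucleophilic ketyl adds to the β-carbon of the acceptor to give a tertiary α-ester radical and because 5-exo attack would create a highly strained trans-fused dioxolane–cyclopentane. The one new stereocentre, C5, is controlled by the trans-fused dioxolane, which holds O3 and O4 equatorial in a chair-like transition state where the bulky HMPA-solvated O–Sm group lies pseudo-equatorial, so that O5 ends up trans to O4 (5S). The step needs cyclisation to outpace pinacol dimerisation, protonation of the intermediates and reduction of the γ-alkoxy enoate product, which the high dilution, the absence of a proton source, −78 °C and slow dosing of just over two equivalents of SmI2 are chosen to secure; the two C2 epimers of 9 converge because C2 becomes sp2.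

Step 9
Reactants: 11 cyclohexenol acetonide
Product: 12 tert-butyl (3R,4R,5S)-5-acetoxy-3,4-(isopropylidenedioxy)cyclohex-1-ene-1-carboxylate
Conditions: Ac2O, pyridine, DMAP (cat.), CH2Cl2, 0 °C → rt
Reagents that add atoms: acetic anhydride, CC(=O)OC(C)=O
Why: DMAP-catalysed acetylation of the only free hydroxyl (O5) proceeds with retention because the C5–O bond is not touched.

Step 10
Reactants: 12 acetate acetonide
Product: 13 tert-butyl (3R,4S,5S)-5-acetoxy-3,4-dihydroxycyclohex-1-ene-1-carboxylate
Conditions: AcOH/H2O (4:1), 45 °C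
Reagents that add atoms: none
Why: Acid-catalysed ketal hydrolysis cleaves the strained trans-fused dioxolane under conditions that spare the tert-butyl ester and the O5 acetate, and no stereocentre is involved (the 4S label reflects only a priority change).

Step 11
Reactants: 13 diol acetate; 14 6-methylheptanoic acid
Product: 16 tert-butyl (3R,4R,5S)-5-acetoxy-4-hydroxy-3-[(6-methylheptanoyl)oxy]cyclohex-1-ene-1-carboxylate, via 6-methylheptanoyl chloride 15 (not isolated)
Conditions: 14, (COCl)2, DMF (cat.), CH2Cl2, rt, concentrate; then 13, 2,4,6-collidine, CH2Cl2, −78 → −40 °C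
Reagents that add atoms: none
Why: Regioselective esterification with an acid chloride and a hindered pyridine base at low temperature should take place at the allylic O3–H, whose only neighbour on the alkene side is the planar C2–H, and not at O4–H, which is flanked by two oxygenated sp3 carbons; the non-nucleophilic base and low temperature suppress acetyl migration from O5.

Step 12
Reactants: 16 O3-monoester; 17 tiglic acid [(2E)-2-methylbut-2-enoic acid]
Product: 19 tert-butyl (3R,4R,5S)-5-acetoxy-3-[(6-methylheptanoyl)oxy]-4-{[(2E)-2-methylbut-2-enoyl]oxy}cyclohex-1-ene-1-carboxylate, via tigloyl 2,4,6-trichlorobenzoyl mixed anhydride 18 (not isolated)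
Conditions: 17, 2,4,6-trichlorobenzoyl chloride, Et3N, toluene, rt; then 16, DMAP, rt → 40 °C
Reagents that add atoms: none
Why: Yamaguchi esterification: DMAP attacks the unhindered tigloyl carbonyl of the mixed anhydride and the acylpyridinium acylates the remaining hindered O4–H without deconjugating the (E)-2-methylbut-2-enoyl unit.

Step 13
Reactants: 19 tert-butyl ester triester
Product: 20 (3R,4R,5S)-5-acetoxy-3-[(6-methylheptanoyl)oxy]-4-{[(2E)-2-methylbut-2-enoyl]oxy}cyclohex-1-ene-1-carboxylic acid (CNP0225437.1)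
Conditions: CF3CO2H/CH2Cl2 (1:4), 0 °C → rt
Reagents that add atoms: none
Why: Acidolysis of the tert-butyl ester (E1 loss of isobutene) frees the acid, while the three secondary esters, which cannot ionise readily next to the electron-poor alkene, should survive.

**Compound list**

1 | dimethyl 2,3-O-isopropylidene-D-tartrate | COC(=O)[C@H]1OC(C)(C)O[C@@H]1C(=O)OC | starting material
2 | 2,3-O-isopropylidene-D-threitol | OC[C@H]1OC(C)(C)O[C@@H]1CO | intermediate
3 | [(4R,5R)-5-({[tert-butyl(dimethyl)silyl]oxy}methyl)-2,2-dimethyl-1,3-dioxolan-4-yl]methanol | OC[C@H]1OC(C)(C)O[C@@H]1CO[Si](C)(C)C(C)(C)C | intermediate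
4 | (4S,5R)-5-({[tert-butyl(dimethyl)silyl]oxy}methyl)-2,2-dimethyl-1,3-dioxolane-4-carbaldehyde | O=C[C@H]1OC(C)(C)O[C@@H]1CO[Si](C)(C)C(C)(C)C | intermediate
5 | tert-butyl acrylate | C=CC(=O)OC(C)(C)C | starting material
6 | tert-butyl 2-[(RS)-hydroxy{(4R,5R)-5-({[tert-butyl(dimethyl)silyl]oxy}methyl)-2,2-dimethyl-1,3-dioxolan-4-yl}methyl]prop-2-enoate | C=C(C(=O)OC(C)(C)C)C(O)[C@H]1OC(C)(C)O[C@@H]1CO[Si](C)(C)C(C)(C)C | intermediate
7 | tert-butyl 2-[(RS)-acetoxy{(4R,5R)-5-({[tert-butyl(dimethyl)silyl]oxy}methyl)-2,2-dimethyl-1,3-dioxolan-4-yl}methyl]prop-2-enoate | C=C(C(=O)OC(C)(C)C)C(OC(C)=O)[C@H]1OC(C)(C)O[C@@H]1CO[Si](C)(C)C(C)(C)C | intermediate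
8 | tert-butyl 2-[(RS)-acetoxy{(4R,5R)-5-(hydroxymethyl)-2,2-dimethyl-1,3-dioxolan-4-yl}methyl]prop-2-enoate | C=C(C(=O)OC(C)(C)C)C(OC(C)=O)[C@H]1OC(C)(C)O[C@@H]1CO | intermediate
9 | tert-butyl 2-[(RS)-acetoxy{(4R,5S)-5-formyl-2,2-dimethyl-1,3-dioxolan-4-yl}methyl]prop-2-enoate | C=C(C(=O)OC(C)(C)C)C(OC(C)=O)[C@H]1OC(C)(C)O[C@@H]1C=O | intermediate
10 | bis-samarium β-acetoxy enolate formed by C5–C6 closure (not isolated) | CC(C)(C)OC(O[Sm](I)I)=C1C[C@H](O[Sm](I)I)[C@H]2OC(C)(C)O[C@@H]2C1OC(C)=O | intermediate
11 | tert-butyl (3R,4R,5S)-5-hydroxy-3,4-(isopropylidenedioxy)cyclohex-1-ene-1-carboxylate | CC(C)(C)OC(=O)C1=C[C@H]2OC(C)(C)O[C@@H]2[C@@H](O)C1 | intermediate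
12 | tert-butyl (3R,4R,5S)-5-acetoxy-3,4-(isopropylidenedioxy)cyclohex-1-ene-1-carboxylate | CC(C)(C)OC(=O)C1=C[C@H]2OC(C)(C)O[C@@H]2[C@@H](OC(C)=O)C1 | intermediate
13 | tert-butyl (3R,4S,5S)-5-acetoxy-3,4-dihydroxycyclohex-1-ene-1-carboxylate | O[C@@H]1[C@@H](OC(C)=O)CC(C(=O)OC(C)(C)C)=C[C@H]1O | intermediate
14 | 6-methylheptanoic acid | CC(C)CCCCC(=O)O | starting material
15 | 6-methylheptanoyl chloride (not isolated) | CC(C)CCCCC(=O)Cl | intermediate
16 | tert-butyl (3R,4R,5S)-5-acetoxy-4-hydroxy-3-[(6-methylheptanoyl)oxy]cyclohex-1-ene-1-carboxylate | O[C@@H]1[C@@H](OC(C)=O)CC(C(=O)OC(C)(C)C)=C[C@H]1OC(=O)CCCCC(C)C | intermediate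
17 | tiglic acid | C/C=C(\C)C(=O)O | starting material
18 | tigloyl 2,4,6-trichlorobenzoyl mixed anhydride (not isolated) | C/C=C(\C)C(=O)OC(=O)c1c(Cl)cc(Cl)cc1Cl | intermediate
19 | tert-butyl (3R,4R,5S)-5-acetoxy-3-[(6-methylheptanoyl)oxy]-4-{[(2E)-2-methylbut-2-enoyl]oxy}cyclohex-1-ene-1-carboxylate | C/C=C(\C)C(=O)O[C@@H]1[C@@H](OC(C)=O)CC(C(=O)OC(C)(C)C)=C[C@H]1OC(=O)CCCCC(C)C | intermediate
20 | (3R,4R,5S)-5-acetoxy-3-[(6-methylheptanoyl)oxy]-4-{[(2E)-2-methylbut-2-enoyl]oxy}cyclohex-1-ene-1-carboxylic acid | C/C=C(\C)C(=O)O[C@@H]1[C@@H](OC(C)=O)CC(C(=O)O)=C[C@H]1OC(=O)CCCCC(C)C | target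

**Step count**

Total steps: 13. Longest linear sequence: 13 (1 → 20).

**Steps most likely to fail**

Step 8. The ketyl or allylsamarium may be lost to intermolecular pinacol coupling or to simple reductive deacetoxylation. The γ-alkoxy enoate product may be reduced further, or closure may occur with poor facial selectivity at C5. The fallback uses known chemistry (Barbier allylation, ring-closing metathesis, Mitsunobu inversion) and makes C1=C2 instead of C5–C6. It sets out from compound 4 and rejoins the route at compound 12.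
- Methylenation of 4 with Ph3P=CH2 (Ph3PCH3Br, KN(SiMe3)2, THF, −78 → 0 °C) gives tert-butyl{[(4R,5R)-5-ethenyl-2,2-dimethyl-1,3-dioxolan-4-yl]methoxy}dimethylsilane F1.
- Bu4NF in THF gives [(4R,5R)-5-ethenyl-2,2-dimethyl-1,3-dioxolan-4-yl]methanol F2.
- Dess–Martin oxidation gives (4S,5R)-5-ethenyl-2,2-dimethyl-1,3-dioxolane-4-carbaldehyde F3.
- Barbier allylation with purchased tert-butyl 2-(bromomethyl)acrylate (Zn dust, THF/sat. aq. NH4Cl, rt) should give, mainly as the Felkin–Anh 4,5-anti isomer, tert-butyl (4R)-4-[(4R,5R)-5-ethenyl-2,2-dimethyl-1,3-dioxolan-4-yl]-4-hydroxy-2-methylidenebutanoate F4.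
- Ring-closing metathesis with the second-generation Grubbs catalyst, RuCl2(=CHPh)(H2IMes)(PCy3), in CH2Cl2 at 40 °C gives the C5 epimer of 11, tert-butyl (3R,4R,5R)-5-hydroxy-3,4-(isopropylidenedioxy)cyclohex-1-ene-1-carboxylate F5.
- Mitsunobu reaction of F5 with acetic acid (PPh3, DIAD, THF, 0 °C) inverts C5 and delivers acetate 12.

Step 11. Discrimination between the two secondary hydroxyls may be incomplete, and the O5 acetate may migrate to O4 while O4–H is free. The fallback reverses the order of the two acylations behind a bulky temporary silyl group, which is more sensitive to the steric difference. It sets out from compound 13 and rejoins at compound 19.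
- TBSOTf (1.05 equiv), 2,6-lutidine, CH2Cl2, −78 °C should silylate the allylic O3 to give tert-butyl (3R,4R,5S)-5-acetoxy-3-{[tert-butyl(dimethyl)silyl]oxy}-4-hydroxycyclohex-1-ene-1-carboxylate F6.
- Yamaguchi tigloylation of O4 (17, 2,4,6-trichlorobenzoyl chloride, Et3N, DMAP, toluene) gives tert-butyl (3R,4R,5S)-5-acetoxy-3-{[tert-butyl(dimethyl)silyl]oxy}-4-{[(2E)-2-methylbut-2-enoyl]oxy}cyclohex-1-ene-1-carboxylate F7.
- HF·pyridine in THF frees O3 to give tert-butyl (3R,4S,5S)-5-acetoxy-3-hydroxy-4-{[(2E)-2-methylbut-2-enoyl]oxy}cyclohex-1-ene-1-carboxylate F8.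
- Acylation of F8 with 6-methylheptanoyl chloride 15 (pyridine, DMAP, CH2Cl2, 0 °C) gives 19.

Step 4. Turnover of the amine-catalysed addition may be very slow with the hindered tert-butyl acrylate, and the aldehyde may be lost to hydration or epimerisation over the long reaction time. The fallback replaces the catalytic equilibrium by a stoichiometric carbonyl addition. It sets out from compound 4 and rejoins at compound 6.
- Hydroalumination of tert-butyl propiolate with i-Bu2AlH in THF containing N-methylmorpholine N-oxide at 0 °C gives the α-aluminoacrylate tert-butyl 2-[bis(2-methylpropyl)alumanyl]prop-2-enoate F9.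
- F9 adds to aldehyde 4 (0 °C → rt) and gives 6 after aqueous work-up.

**Further compounds**

F1 | step 8 | tert-butyl{[(4R,5R)-5-ethenyl-2,2-dimethyl-1,3-dioxolan-4-yl]methoxy}dimethylsilane | C=C[C@H]1OC(C)(C)O[C@@H]1CO[Si](C)(C)C(C)(C)C
F2 | step 8 | [(4R,5R)-5-ethenyl-2,2-dimethyl-1,3-dioxolan-4-yl]methanol | C=C[C@H]1OC(C)(C)O[C@@H]1CO
F3 | step 8 | (4S,5R)-5-ethenyl-2,2-dimethyl-1,3-dioxolane-4-carbaldehyde | C=C[C@H]1OC(C)(C)O[C@@H]1C=O
F4 | step 8 | tert-butyl (4R)-4-[(4R,5R)-5-ethenyl-2,2-dimethyl-1,3-dioxolan-4-yl]-4-hydroxy-2-methylidenebutanoate | C=C[C@H]1OC(C)(C)O[C@@H]1[C@H](O)CC(=C)C(=O)OC(C)(C)C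
F5 | step 8 | tert-butyl (3R,4R,5R)-5-hydroxy-3,4-(isopropylidenedioxy)cyclohex-1-ene-1-carboxylate | CC(C)(C)OC(=O)C1=C[C@H]2OC(C)(C)O[C@@H]2[C@H](O)C1
F6 | step 11 | tert-butyl (3R,4R,5S)-5-acetoxy-3-{[tert-butyl(dimethyl)silyl]oxy}-4-hydroxycyclohex-1-ene-1-carboxylate | O[C@@H]1[C@@H](OC(C)=O)CC(C(=O)OC(C)(C)C)=C[C@H]1O[Si](C)(C)C(C)(C)C
F7 | step 11 | tert-butyl (3R,4R,5S)-5-acetoxy-3-{[tert-butyl(dimethyl)silyl]oxy}-4-{[(2E)-2-methylbut-2-enoyl]oxy}cyclohex-1-ene-1-carboxylate | C/C=C(\C)C(=O)O[C@@H]1[C@@H](OC(C)=O)CC(C(=O)OC(C)(C)C)=C[C@H]1O[Si](C)(C)C(C)(C)C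
F8 | step 11 | tert-butyl (3R,4S,5S)-5-acetoxy-3-hydroxy-4-{[(2E)-2-methylbut-2-enoyl]oxy}cyclohex-1-ene-1-carboxylate | C/C=C(\C)C(=O)O[C@@H]1[C@@H](OC(C)=O)CC(C(=O)OC(C)(C)C)=C[C@H]1O
F9 | step 4 | tert-butyl 2-[bis(2-methylpropyl)alumanyl]prop-2-enoate | C=C([Al](CC(C)C)CC(C)C)C(=O)OC(C)(C)C
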